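## The problem

Compound 24 is a (2S)-flavanone in which benzene ring A is fused through C4a–C8a to dihydropyranone ring C and C2 carries the 3,5-dihydroxyphenyl ring B. Every carbon of ring A is substituted: oxygen on C5, C7 and C8a, carbon on C4a, C6 and C8, the last two as prenyl groups. The customary entry, C-prenylation of a phloroglucinol, must distinguish C from O and C6 from C8 and stop at two groups, so it tends to give mixtures. C2 is the only stereocentre; it is benzylic, β to the C4 ketone and bonded to a phenolic oxygen, so base or heat can open ring C to the chalcone and racemise it. No second centre can set or repair it, so it must come from a reagent-controlled step and then be kept from base and heat. The two trisubstituted olefins lie ortho to phenols and close to chromans in strong acid, and they rule out hydrogenolysis and hard electrophiles. The feature that opens another road is the strict alternation of oxygen and carbon around ring A: it is the pattern of a head-to-tail trimer of three oxygen-substituted alkynes (C8a≡C8, C4a≡C5, C6≡C7), two of which are already joined by the chain C4–C3–C2–O1 that becomes ring C.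

## Retrosynthesis

**24 from 23.** The last cut removes four O-protecting groups: two aryl tert-butyl ethers on ring A and two methoxymethyl (MOM) ethers on ring B. tert-Butyl is chosen for ring A because tert-butoxyalkynes are easily made and, unlike benzyl or allyl ynol ethers, have no sigmatropic escape. MOM is chosen for ring B because it survives KH, butyllithium, hydride and fluoride and falls to the same mild acid. The forward step must free four phenols without protonating the prenyl olefins.

**23 from 20 and 22.** Three ring A bonds are cut: C4a–C8a, C5–C6 and C7–C8. This opens rings A and C together and leaves the open-chain diyne 20 (an ynone and an ynol ether linked by C4–C3–C2–O1) and the monoalkyne 22. Cutting O1–C2, O1–C8a or C2–C3 instead would leave ring A intact, so the hexasubstituted arene would still have to be made by phloroglucinol substitution; cutting only the prenyl bonds leaves the same problem in another form. After the chosen cut no arene ring A remains, both prenyl groups already sit on alkyne carbons, and the only stereocentre lies in the tether. The forward reaction must be a cross-cyclotrimerisation at room temperature under neutral conditions, with 22 inserting in one orientation.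

**22 from 17 and 9.** Cutting C6–C1″ of 22 gives a tert-butoxyacetylide and prenyl bromide 9. The acetylide is the sodium salt 21, made from tert-butoxyethyne 17 with NaN(SiMe3)2. An amide base in slight deficit leaves no strong base beside the base-sensitive skipped enyne, and the forward step is a plain SN2 alkylation at a primary allylic carbon.

**17 from 15; 15 from 14 and 7.** The terminal ynol ether 17 is the protonated form of lithium tert-butoxyacetylide 16, which comes from tert-butyl (E)-1,2-dichlorovinyl ether 15 and butyllithium. Compound 15 is the adduct of potassium tert-butoxide 14 and trichloroethylene 7, both commodity chemicals. Isolating 17 is preferred to generating 16 from 15 for each use: one titrated batch serves both branches, each acetylide is then made with one equivalent of a base matched to its electrophile, and no surplus butyllithium meets aldehyde 13 or bromide 9.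

**20 from 19; 19 from 13 and 17.** Cutting C4–C4a leads through the propargylic alcohol 19 to the aldehyde 13 and the bromomagnesium acetylide 18, formed from 17 and EtMgBr. Acylating a tert-butoxyacetylide with an ester or amide would save the oxidation, but no such carbonyl group survives the butyllithium needed earlier for the C2 ynol ether. Aldehyde addition followed by a neutral oxidation is therefore preferred, and the magnesium acetylide is chosen because it is less basic toward the enolisable β-alkynyloxy aldehyde. The carbinol centre of 19 is erased, so it needs no control.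

**13 from 12, 11, 8 and 6.** The aldehyde is the oxidised form of alcohol 12, which is the desilylated form of 11. Cutting C8–C1″ of 11 gives the lithium acetylide 10 and 9. Acetylide 10 arises from the dichlorovinyl ether 8, and cutting O1–C8a of 8 gives the secondary alcohol 6 and 7. The C2–O bond is never broken, so the configuration of 6 is carried through. A triisopropylsilyl ether on the primary oxygen is preferred to a tert-butyldimethylsilyl ether because it should not migrate to the neighbouring potassium alkoxide.

**6 from 5, 4, 3, 2 and 1.** Alcohol 6 is the mono-silylated diol 5, which is the reduction product of the β-hydroxy ester 4. The stereocentre is traced to the aryl ketone 3 (cut of C2–H), a privileged substrate for asymmetric transfer hydrogenation. Cutting C2–C3 of 3 gives the benzoate 2 and an acetate enolate, and 2 is the bis-MOM ether of methyl 3,5-dihydroxybenzoate 1. Everything before the key step is standard chemistry on achiral or singly stereogenic open-chain compounds.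

## Roads not taken

**Alternative 1:** ortho-quinone methide cycloaddition.
- *Cut:* O1–C2 and C3–C4 of ring C.
- *Forward step:* the salicylaldehyde A1 and an orthoformate give, under a chiral Brønsted acid, a 4-methoxy ortho-quinone methide. This adds the ring B styrene A2 to form the 2,4-cis 4-methoxyflavan A3.
- *Merits:* it is convergent, and ring C and the C2 configuration arise in one catalytic step from two simple arenes.
- *Weak points:*
  - The oxygens of A2 are meta to the vinyl group, so it is not the electron-rich styrene such cycloadditions need; rate and enantioselectivity are doubtful.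
  - C4 arrives as a methyl ether and needs two more steps to become the ketone.
  - The benzyl ethers must be removed before any prenyl group is present, since hydrogenolysis would not spare the olefins.
  - Both prenyl groups are still missing. Placing them on C6 and C8 is the phloroglucinol selectivity problem itself, now on a flavanone with a racemisable C2.
- *Comparison:* in setting C2 this road is more direct than the adopted plan, which spends steps 2 to 5 on a centre that its key step only carries along. Against that, the adopted plan delivers ring A complete, with both prenyl groups placed by construction.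

**Alternative 2:** double aromatic Claisen rearrangement, then cross-metathesis.
- *Cut:* C6–C1″ and C8–C1″; no ring is opened.
- *Forward step:* heating the bis(allyl) ether A4 moves both allyl groups to carbon and gives the diallyl flavanone A5. Cross-metathesis with a 2-methylpropenyl donor under a second-generation Grubbs catalyst then turns allyl into prenyl.
- *Merits:* every step is a known reaction on this substrate class. Two allyl groups have exactly two free positions, so the regiochemistry settles itself.
- *Weak points:*
  - The rearrangement needs high temperature unless a Lewis acid is used, and it frees the 5-hydroxyl on a flavanone whose C2 can racemise by ring opening.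
  - A4 must already be a single enantiomer, which calls for a separate asymmetric flavanone synthesis that this road does not provide.
- *Comparison:* in the reliability of its individual steps this road is better than the adopted plan, and its length is similar. The adopted plan sets against it a C2 centre made by a dependable ketone reduction and never heated or exposed to base, no substitution chemistry on an enolisable flavanone, and a ring A assembled in one operation. The price is an unproven key step, for which a classical fallback is given below.

**Alternative 3:** aryl triflate etherification.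
- *Cut:* O1–C8a.
- *Forward step:* a zerovalent palladium catalyst carrying a bulky dialkylbiarylphosphine couples the C2 hydroxyl of the triflate diol A6 with its C8a triflate. C2 is retained and the product is the flavan-4-ol A7.
- *Merits:* intramolecular aryl etherification with secondary alcohols is a known reaction type, and C2 can come from standard asymmetric carbonyl chemistry.
- *Weak points:*
  - The triflate sits between a prenyl group and the side chain on a very electron-rich ring, so oxidative addition will be slow.
  - The palladium alkoxide of a secondary benzylic alcohol can lose a β-hydride instead of forming the C–O bond.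
  - A6 is itself a hexasubstituted arene. It must be made by phloroglucinol chemistry, with three phenolic oxygens told apart.
  - C4 must be set as a stereocentre only to be oxidised afterwards.
- *Comparison:* the ring closure has better precedent than step 15, but the ring A problem is only moved into the precursor. The adopted plan removes that problem, at the cost of more delicate intermediates.

Key step: step 15

## Route

Remark on the chemistry: flavanone numbering (O1, C2, C3, C4, C4a, C5 to C8, C8a) is used for the corresponding atoms of open-chain intermediates. Compound 19 is carried as a mixture of epimers at its carbinol carbon, which becomes the C4 ketone in step 13. tert-Butoxyethyne 17 is assumed to be handled as a cold, titrated stock solution and not as the neat liquid.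

Step 1
Reactants: 1 methyl 3,5-dihydroxybenzoate
Product: 2 methyl 3,5-bis(methoxymethoxy)benzoate
Conditions: MOMCl (2.5 equiv), i-Pr2NEt (3 equiv), CH2Cl2, 0 °C → rt
Reagents that add atoms: chloromethyl methyl ether (MOMCl), COCCl
Why: O-alkylation of both phenols to acetals; the MOM ethers withstand the amide base, hydride, KH, butyllithium and fluoride used later and fall in the last step to the same acid as the tert-butyl ethers.

Step 2
Reactants: 2 methyl 3,5-bis(methoxymethoxy)benzoate
Product: 3 tert-butyl 3-[3,5-bis(methoxymethoxy)phenyl]-3-oxopropanoate
Conditions: t-BuOAc (2.2 equiv), LiN(SiMe3)2 (2.3 equiv), THF, −78 °C; then 2, −78 → 0 °C; aq NH4Cl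
Reagents that add atoms: tert-butyl acetate, CC(=O)OC(C)(C)C
Why: Crossed Claisen condensation forming C2–C3; the lithium enolate of tert-butyl acetate does not self-condense at −78 °C, 2 cannot enolise, and the second equivalent of enolate deprotonates the β-keto ester and drives the addition to completion.

Step 3
Reactants: 3 tert-butyl 3-[3,5-bis(methoxymethoxy)phenyl]-3-oxopropanoate
Product: 4 tert-butyl (S)-3-[3,5-bis(methoxymethoxy)phenyl]-3-hydroxypropanoate
Conditions: RuCl(p-cymene)[(S,S)-TsDPEN] (1 mol %), HCO2H/Et3N (5:2), DMF, 40 °C
Reagents that add atoms: none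
Why: Noyori–Ikariya asymmetric transfer hydrogenation of an aryl ketone; the (S,S)-catalyst, which gives (S)-1-arylethanols, should deliver hydride to the same face here and set the (S)-carbinol that becomes C2, the aryl group being oriented by its contact with the cymene ligand. The buffered medium should leave the MOM ethers intact.

Step 4
Reactants: 4 tert-butyl (S)-3-[3,5-bis(methoxymethoxy)phenyl]-3-hydroxypropanoate
Product: 5 (S)-1-[3,5-bis(methoxymethoxy)phenyl]propane-1,3-diol
Conditions: LiAlH4, THF, 0 °C → rt
Reagents that add atoms: none
Why: Hydride reduction of the ester to the primary alcohol; the carbinol centre is not involved.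

Step 5
Reactants: 5 (S)-1-[3,5-bis(methoxymethoxy)phenyl]propane-1,3-diol
Product: 6 (S)-1-[3,5-bis(methoxymethoxy)phenyl]-3-(triisopropylsilyloxy)propan-1-ol
Conditions: TIPSCl (1.05 equiv), imidazole, DMF, 0 °C
Reagents that add atoms: chlorotriisopropylsilane, CC(C)[Si](Cl)(C(C)C)C(C)C
Why: Selective silylation of the primary hydroxyl beside a secondary benzylic one; the bulky triisopropylsilyl group should not migrate to the potassium alkoxide formed in step 6.

Step 6
Reactants: 6 (S)-1-[3,5-bis(methoxymethoxy)phenyl]-3-(triisopropylsilyloxy)propan-1-ol; 7 trichloroethylene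
Product: 8 {(S)-3-[3,5-bis(methoxymethoxy)phenyl]-3-[(E)-1,2-dichlorovinyloxy]propoxy}triisopropylsilane
Conditions: KH (1.5 equiv), THF, 0 °C; then 7 (1.2 equiv), −40 °C → rt
Reagents that add atoms: none
Why: First stage of the Greene ynol ether synthesis: the alkoxide dehydrochlorinates 7 and adds anti to the resulting dichloroacetylene, forming O1–C8a as the (E)-dichlorovinyl ether. The C2–O bond is not broken, so the configuration is retained.

Step 7
Reactants: 8 {(S)-3-[3,5-bis(methoxymethoxy)phenyl]-3-[(E)-1,2-dichlorovinyloxy]propoxy}triisopropylsilane; 9 prenyl bromide (1-bromo-3-methylbut-2-ene)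
Product: 11 {(S)-3-[3,5-bis(methoxymethoxy)phenyl]-3-(5-methylhex-4-en-1-ynyloxy)propoxy}triisopropylsilane, via lithium acetylide 10 (not isolated)
Conditions: n-BuLi (2.1 equiv), THF, −78 → −40 °C; then HMPA, 9 (1.5 equiv), −78 → −20 °C
Reagents that add atoms: none
Why: Second stage of the Greene sequence: deprotonation and loss of LiCl give the chloroalkynyl ether, chlorine–lithium exchange gives the lithium alkoxyacetylide 10, and SN2 alkylation at the primary carbon of 9 forms C8–C1″. Exact stoichiometry and low temperature keep butyllithium from the benzylic C–H and from the ring position between the MOM groups.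

Step 8
Reactants: 11 {(S)-3-[3,5-bis(methoxymethoxy)phenyl]-3-(5-methylhex-4-en-1-ynyloxy)propoxy}triisopropylsilane
Product: 12 (S)-3-[3,5-bis(methoxymethoxy)phenyl]-3-(5-methylhex-4-en-1-ynyloxy)propan-1-ol
Conditions: TBAF, THF, 0 °C → rt
Reagents that add atoms: none
Why: Fluoride cleavage of the silyl ether; ynol ethers tolerate basic fluoride, and a cold neutral aqueous work-up avoids their hydration.

Step 9
Reactants: 12 (S)-3-[3,5-bis(methoxymethoxy)phenyl]-3-(5-methylhex-4-en-1-ynyloxy)propan-1-ol
Product: 13 (S)-3-[3,5-bis(methoxymethoxy)phenyl]-3-(5-methylhex-4-en-1-ynyloxy)propanal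
Conditions: Dess–Martin periodinane, NaHCO3, CH2Cl2, 0 °C
Reagents that add atoms: none
Why: Dess–Martin oxidation; the bicarbonate buffer takes up acetic acid before it can add to the ynol ether, and no amine base is present to expel the alkynyloxy group β to the new aldehyde. The aldehyde is used at once.

Step 10
Reactants: 14 potassium tert-butoxide; 7 trichloroethylene
Product: 15 tert-butyl (E)-1,2-dichlorovinyl ether
Conditions: THF, −40 °C → rt; distillation under reduced pressure
Reagents that add atoms: none
Why: The same alkoxide addition to dichloroacetylene generated in the flask as in step 6, here with the tertiary alkoxide; 15 is converted in step 11 into the alkyne that serves steps 12 and 14.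

Step 11
Reactants: 15 tert-butyl (E)-1,2-dichlorovinyl ether
Product: 17 tert-butoxyethyne, via lithium tert-butoxyacetylide 16 (not isolated)
Conditions: n-BuLi (2.05 equiv), Et2O, −78 → −40 °C; MeOH (1.05 equiv), −78 °C; cold water wash, K2CO3; kept at −20 °C as a stock solution in Et2O/hexanes, assayed by 1H NMR against an internal standard
Reagents that add atoms: none
Why: Second stage of the Greene ynol ether synthesis with a proton as the electrophile: butyllithium eliminates HCl from 15, chlorine–lithium exchange on the chloroalkynyl ether gives 16, and methanol protonates it at −78 °C. The product is kept cold because tert-butyl ynol ethers lose isobutene on warming, and the 1-chlorobutane that accompanies it in solution is inert in steps 12 and 14.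

Step 12
Reactants: 13 (S)-3-[3,5-bis(methoxymethoxy)phenyl]-3-(5-methylhex-4-en-1-ynyloxy)propanal; 17 tert-butoxyethyne
Product: 19 (5S)-5-[3,5-bis(methoxymethoxy)phenyl]-1-tert-butoxy-5-(5-methylhex-4-en-1-ynyloxy)pent-1-yn-3-ol (both C3 epimers), via bromomagnesium tert-butoxyacetylide 18 (not isolated)
Conditions: 17 (1.5 equiv), EtMgBr (1.4 equiv), THF, 0 °C → rt; then 13, −40 → 0 °C; pH 7 buffer
Reagents that add atoms: none
Why: Alkoxyethynyl Grignard addition to an aldehyde, the first stage of the Arens–van Dorp sequence: EtMgBr deprotonates 17 to 18, whose 1,2-addition to 13 forms C4–C4a. The magnesium acetylide is less basic than a lithium acetylide and no alkyllithium is present, so enolisation of 13 and loss of its β-alkynyloxy group should not compete. The new carbinol centre is not controlled and is removed in step 13; the neutral quench avoids acid-induced Meyer–Schuster rearrangement of the 3-alkoxypropargylic alcohol.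

Step 13
Reactants: 19 (5S)-5-[3,5-bis(methoxymethoxy)phenyl]-1-tert-butoxy-5-(5-methylhex-4-en-1-ynyloxy)pent-1-yn-3-ol
Product: 20 (S)-5-[3,5-bis(methoxymethoxy)phenyl]-1-tert-butoxy-5-(5-methylhex-4-en-1-ynyloxy)pent-1-yn-3-one
Conditions: MnO2 (activated, excess), CH2Cl2, 0 °C → rt
Reagents that add atoms: none
Why: MnO2 oxidation of a propargylic alcohol to the ynone; the oxidant is heterogeneous and neutral, so neither ynol ether meets acid and the β-alkynyloxy ketone meets no base.

Step 14
Reactants: 17 tert-butoxyethyne; 9 prenyl bromide (1-bromo-3-methylbut-2-ene)
Product: 22 tert-butyl 5-methylhex-4-en-1-ynyl ether, via sodium tert-butoxyacetylide 21 (not isolated)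
Conditions: 17 (1.0 equiv), NaN(SiMe3)2 (0.95 equiv), THF, −78 °C; then DMPU, 9 (0.9 equiv), −78 → 0 °C; bulb-to-bulb distillation below 30 °C
Reagents that add atoms: none
Why: Acetylide alkylation forming C6–C1″, the classical route from a metalated alkoxyacetylene to a 1-alkoxy-1-alkyne: NaN(SiMe3)2 deprotonates 17 to the sodium acetylide 21, which displaces bromide at the primary carbon of 9 (SN2) in THF/DMPU. The base is kept below one equivalent so that none remains to shift the skipped enyne to an allenyl ether, and the product is kept cold because tert-butyl ynol ethers lose isobutene on warming.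

Step 15
Reactants: 20 (S)-5-[3,5-bis(methoxymethoxy)phenyl]-1-tert-butoxy-5-(5-methylhex-4-en-1-ynyloxy)pent-1-yn-3-one; 22 tert-butyl 5-methylhex-4-en-1-ynyl ether
Product: 23 (S)-5,7-di-tert-butoxy-3',5'-bis(methoxymethoxy)-6,8-diprenylflavanone
Conditions: [Rh(cod)2]BF4 (10 mol %), rac-BINAP (10 mol %), CH2Cl2, H2 then Ar (catalyst activation); 22 (3 equiv), 20 added over 4 h, rt
Reagents that add atoms: none
Why: Proposed new method: the cationic monovalent rhodium bisphosphine fragment should take up the two tethered alkynes of 20 and couple them oxidatively, which forms C4a–C8a and a rhodacyclopentadiene fused to the new six-membered ring C; ring C thus closes by intramolecular alkyne–alkyne coupling at the metal across the C4–C3–C2–O1 tether. Coordination and insertion of 22 and C–C reductive elimination then form C5–C6 and C7–C8, so ring A closes as the last event of a formal [2+2+2] cycloaddition in which 22 supplies C6 and C7. The closest known reaction type is the [2+2+2] cycloaddition of 1,7-diynes with monoalkynes under cationic rhodium/BINAP-type catalysis at room temperature, which accepts alkynyl ethers and pairs electron-poor with electron-rich alkynes; a diyne that is both ynone and ynol ether, joined to an internal ynol ether to give a hexasubstituted phloroglucinol ring, has not been shown. The selectivity needed is the orientation of 22, whose prenyl-bearing carbon must bond to C5 and whose oxygen-bearing carbon to C8. Two things in the substrates should secure it: each alkyne is polarised with its oxygen-bearing carbon as acceptor and its carbon-substituted end as donor (at C5 the ketone adds to this), so only the head-to-tail array joins donor to acceptor at all three new bonds, and the reverse orientation would place two tert-butoxy groups on neighbouring carbons. Cross-selectivity over trimerisation of 22 rests on the intramolecular first coupling, the excess of 22 and the slow addition of 20. No stereocentre is formed, and C2, which lies in the tether and takes no part in bond making, should be carried through unchanged. Room temperature and a neutral, dry medium are essential because the benzylic and tert-butyl ynol ethers fragment to ketenes on heating and hydrate with acid.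

Step 16
Reactants: 23 (S)-5,7-di-tert-butoxy-3',5'-bis(methoxymethoxy)-6,8-diprenylflavanone
Product: 24 (S)-5,7,3',5'-tetrahydroxy-6,8-diprenylflavanone
Conditions: HCl (3 M aq)/MeOH, 40 °C
Reagents that add atoms: none
Why: Acid solvolysis of the MOM acetals and the aryl tert-butyl ethers. The C5 ether is activated by the neighbouring C4 carbonyl and the C7 ether by its two ortho substituents, so both should leave at least as readily as MOM, the tert-butyl groups ending as 2-methylpropene. Dilute methanolic HCl is the usual way to unmask prenylated flavanones and is below the acidity at which ortho-prenylphenols close to chromans.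

## Compound list

1 | methyl 3,5-dihydroxybenzoate | COC(=O)c1cc(O)cc(O)c1 | starting material
2 | methyl 3,5-bis(methoxymethoxy)benzoate | COC(=O)c1cc(OCOC)cc(OCOC)c1 | intermediate
3 | tert-butyl 3-[3,5-bis(methoxymethoxy)phenyl]-3-oxopropanoate | CC(C)(C)OC(=O)CC(=O)c1cc(OCOC)cc(OCOC)c1 | intermediate
4 | tert-butyl (S)-3-[3,5-bis(methoxymethoxy)phenyl]-3-hydroxypropanoate | CC(C)(C)OC(=O)C[C@@H](c1cc(OCOC)cc(OCOC)c1)O | intermediate
5 | (S)-1-[3,5-bis(methoxymethoxy)phenyl]propane-1,3-diol | OCC[C@@H](c1cc(OCOC)cc(OCOC)c1)O | intermediate
6 | (S)-1-[3,5-bis(methoxymethoxy)phenyl]-3-(triisopropylsilyloxy)propan-1-ol | CC(C)[Si](C(C)C)(C(C)C)OCC[C@@H](c1cc(OCOC)cc(OCOC)c1)O | intermediate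
7 | trichloroethylene | ClC=C(Cl)Cl | starting material
8 | {(S)-3-[3,5-bis(methoxymethoxy)phenyl]-3-[(E)-1,2-dichlorovinyloxy]propoxy}triisopropylsilane | CC(C)[Si](C(C)C)(C(C)C)OCC[C@@H](c1cc(OCOC)cc(OCOC)c1)O/C(Cl)=C\Cl | intermediate
9 | prenyl bromide (1-bromo-3-methylbut-2-ene) | CC(C)=CCBr | starting material
10 | ({(S)-1-[3,5-bis(methoxymethoxy)phenyl]-3-(triisopropylsilyloxy)propoxy}ethynyl)lithium | CC(C)[Si](C(C)C)(C(C)C)OCC[C@@H](c1cc(OCOC)cc(OCOC)c1)OC#C[Li] | intermediate (not isolated)
11 | {(S)-3-[3,5-bis(methoxymethoxy)phenyl]-3-(5-methylhex-4-en-1-ynyloxy)propoxy}triisopropylsilane | CC(C)[Si](C(C)C)(C(C)C)OCC[C@@H](c1cc(OCOC)cc(OCOC)c1)OC#CCC=C(C)C | intermediate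
12 | (S)-3-[3,5-bis(methoxymethoxy)phenyl]-3-(5-methylhex-4-en-1-ynyloxy)propan-1-ol | OCC[C@@H](c1cc(OCOC)cc(OCOC)c1)OC#CCC=C(C)C | intermediate
13 | (S)-3-[3,5-bis(methoxymethoxy)phenyl]-3-(5-methylhex-4-en-1-ynyloxy)propanal | O=CC[C@@H](c1cc(OCOC)cc(OCOC)c1)OC#CCC=C(C)C | intermediate
14 | potassium tert-butoxide | CC(C)(C)[O-].[K+] | starting material
15 | tert-butyl (E)-1,2-dichlorovinyl ether | CC(C)(C)O/C(Cl)=C\Cl | intermediate
16 | lithium tert-butoxyacetylide | CC(C)(C)OC#C[Li] | intermediate (not isolated)
17 | tert-butoxyethyne (tert-butyl ethynyl ether) | CC(C)(C)OC#C | intermediate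
18 | bromomagnesium tert-butoxyacetylide, i.e. (tert-butoxyethynyl)magnesium bromide | CC(C)(C)OC#C[Mg]Br | intermediate (not isolated)
19 | (5S)-5-[3,5-bis(methoxymethoxy)phenyl]-1-tert-butoxy-5-(5-methylhex-4-en-1-ynyloxy)pent-1-yn-3-ol (both C3 epimers) | CC(C)(C)OC#CC(O)C[C@@H](c1cc(OCOC)cc(OCOC)c1)OC#CCC=C(C)C | intermediate
20 | (S)-5-[3,5-bis(methoxymethoxy)phenyl]-1-tert-butoxy-5-(5-methylhex-4-en-1-ynyloxy)pent-1-yn-3-one | CC(C)(C)OC#CC(=O)C[C@@H](c1cc(OCOC)cc(OCOC)c1)OC#CCC=C(C)C | intermediate
21 | sodium tert-butoxyacetylide | CC(C)(C)OC#C[Na] | intermediate (not isolated)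
22 | tert-butyl 5-methylhex-4-en-1-ynyl ether | CC(C)=CCC#COC(C)(C)C | intermediate
23 | (S)-5,7-di-tert-butoxy-3',5'-bis(methoxymethoxy)-6,8-diprenylflavanone | CC(C)=CCc1c(OC(C)(C)C)c(CC=C(C)C)c2c(c1OC(C)(C)C)C(=O)C[C@@H](c1cc(OCOC)cc(OCOC)c1)O2 | intermediate
24 | (S)-5,7,3',5'-tetrahydroxy-6,8-diprenylflavanone, i.e. (2S)-2-(3,5-dihydroxyphenyl)-5,7-dihydroxy-6,8-bis(3-methylbut-2-enyl)chroman-4-one | CC(C)=CCc1c(O)c(CC=C(C)C)c2c(c1O)C(=O)C[C@@H](c1cc(O)cc(O)c1)O2 | target

## Step count and least certain steps

Total step count: 16. Longest linear sequence: 13 (steps 1 to 9, 12, 13, 15, 16). Steps 10, 11 and 14 form the side branch through 17 to 22; 17 also enters step 12.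

**Step 15 (key step).**
- What may go wrong:
  - trimerisation of 22 with itself, or oligomerisation of 20, may outrun the cross reaction;
  - 22 may insert in the reverse orientation;
  - the Lewis acidic cationic rhodium may trigger ketene formation or hydration of the ynol ethers, or loss of the alkynyloxy group β to the ketone, before the rings close.
- Fallback: it uses known chemistry, builds ring A from a phloroglucinol, sets out from 2 and comes back at 24. Reduction of 2 with i-Bu2AlH at −78 °C gives 3,5-bis(methoxymethoxy)benzaldehyde F1. Commercial 2,4,6-trihydroxyacetophenone is C-prenylated twice with 9 in aqueous KOH to give 2,4,6-trihydroxy-3,5-diprenylacetophenone F2, which is separated from mono- and O-prenylated material. MOMCl and i-Pr2NEt then protect two of its hydroxyls to give 2-hydroxy-4,6-bis(methoxymethoxy)-3,5-diprenylacetophenone F3; the third hydroxyl stays free in its hydrogen bond to the ketone. Claisen–Schmidt condensation of F3 with F1 (KOH, EtOH) gives the chalcone F4. NaOAc in refluxing EtOH closes F4 by oxa-Michael addition to the racemic tetrakis(methoxymethoxy)flavanone F5. Preparative chromatography on a chiral stationary phase isolates the (S)-enantiomer F6, which the conditions of step 16 convert into 24.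

**Step 7.**
- What may go wrong:
  - the acetylide may attack the tertiary end of the allylic bromide (SN2′);
  - base may shift the skipped enyne to an allenyl ether;
  - surplus butyllithium may metalate the benzylic C2–H or the ring between the MOM groups.
- Fallback: it sets out from 8 and comes back at 11. The lithium acetylide 10 is quenched with methanol at −78 °C to give the terminal ethynyl ether F7. This is coupled with 9 under copper catalysis (CuI, K2CO3, NaI, DMF, rt). The C–C bond then forms through a copper acetylide under weakly basic conditions, and no organolithium meets the allylic halide or the product.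

**Step 13 (with step 12).**
- What may go wrong:
  - acidic sites on the oxidant or on silica may cause Meyer–Schuster rearrangement or hydration of 19;
  - the ynone 20 may lose its alkynyloxy group by β-elimination once the ketone is present.
- Fallback: it sets out from 19 and comes back at 23, moving the oxidation behind the ring construction. Silylation of 19 (Et3SiCl, imidazole) gives the triethylsilyl ether F8. The cyclotrimerisation of step 15 is run on F8 with 22 to give the 4-silyloxyflavan F9; the three alkynes keep the same polarisation, but this cycloaddition is no better precedented than step 15. TBAF frees the flavan-4-ol F10, and Dess–Martin oxidation of the benzylic alcohol gives 23.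

**Step 16.**
- What may go wrong:
  - a prenyl olefin may be protonated and close onto the neighbouring free phenol (chroman formation);
  - the released tert-butyl cation may alkylate ring B before all four groups are gone;
  - cleavage of the unactivated MOM ethers may be incomplete under conditions mild enough for the olefins.
- Fallback: it sets out from 23 and comes back at 24, replacing protic solvolysis by silyl transfer in two stages. Me3SiOTf and 2,6-lutidine in CH2Cl2 at 0 °C convert the two aryl tert-butyl ethers into silyl ethers with loss of isobutene; mild aqueous work-up gives 5,7-dihydroxy-3',5'-bis(methoxymethoxy)-6,8-diprenylflavanone F11. Me3SiOTf and 2,2′-bipyridyl in MeCN then exchange the aromatic MOM ethers for silyl ethers through a bipyridinium acetal salt, and water releases 24. No Brønsted acid able to protonate the olefins is present at any point.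

## Further compounds

F1 | step 15 | 3,5-bis(methoxymethoxy)benzaldehyde | COCOc1cc(C=O)cc(OCOC)c1
F2 | step 15 | 1-[2,4,6-trihydroxy-3,5-bis(3-methylbut-2-enyl)phenyl]ethanone | CC(=O)c1c(O)c(CC=C(C)C)c(O)c(CC=C(C)C)c1O
F3 | step 15 | 1-[2-hydroxy-4,6-bis(methoxymethoxy)-3,5-bis(3-methylbut-2-enyl)phenyl]ethanone | CC(=O)c1c(O)c(CC=C(C)C)c(OCOC)c(CC=C(C)C)c1OCOC
F4 | step 15 | (E)-3-[3,5-bis(methoxymethoxy)phenyl]-1-[2-hydroxy-4,6-bis(methoxymethoxy)-3,5-bis(3-methylbut-2-enyl)phenyl]prop-2-en-1-one | COCOc1cc(/C=C/C(=O)c2c(O)c(CC=C(C)C)c(OCOC)c(CC=C(C)C)c2OCOC)cc(OCOC)c1
F5 | step 15 | rac-5,7,3',5'-tetrakis(methoxymethoxy)-6,8-diprenylflavanone | CC(C)=CCc1c(OCOC)c(CC=C(C)C)c2c(c1OCOC)C(=O)CC(c1cc(OCOC)cc(OCOC)c1)O2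
F6 | step 15 | (S)-5,7,3',5'-tetrakis(methoxymethoxy)-6,8-diprenylflavanone | CC(C)=CCc1c(OCOC)c(CC=C(C)C)c2c(c1OCOC)C(=O)C[C@@H](c1cc(OCOC)cc(OCOC)c1)O2
F7 | step 7 | {(S)-3-[3,5-bis(methoxymethoxy)phenyl]-3-(ethynyloxy)propoxy}triisopropylsilane | CC(C)[Si](C(C)C)(C(C)C)OCC[C@@H](c1cc(OCOC)cc(OCOC)c1)OC#C
F8 | step 13 | {[(5S)-5-[3,5-bis(methoxymethoxy)phenyl]-1-tert-butoxy-5-(5-methylhex-4-en-1-ynyloxy)pent-1-yn-3-yl]oxy}triethylsilane (both C3 epimers) | CC(C)(C)OC#CC(O[Si](CC)(CC)CC)C[C@@H](c1cc(OCOC)cc(OCOC)c1)OC#CCC=C(C)C
F9 | step 13 | (2S)-5,7-di-tert-butoxy-3',5'-bis(methoxymethoxy)-6,8-diprenyl-4-(triethylsilyloxy)flavan (both C4 epimers) | CC(C)=CCc1c(OC(C)(C)C)c(CC=C(C)C)c2c(c1OC(C)(C)C)C(O[Si](CC)(CC)CC)C[C@@H](c1cc(OCOC)cc(OCOC)c1)O2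
F10 | step 13 | (2S)-5,7-di-tert-butoxy-3',5'-bis(methoxymethoxy)-6,8-diprenylflavan-4-ol (both C4 epimers) | CC(C)=CCc1c(OC(C)(C)C)c(CC=C(C)C)c2c(c1OC(C)(C)C)C(O)C[C@@H](c1cc(OCOC)cc(OCOC)c1)O2
F11 | step 16 | (S)-5,7-dihydroxy-3',5'-bis(methoxymethoxy)-6,8-diprenylflavanone | CC(C)=CCc1c(O)c(CC=C(C)C)c2c(c1O)C(=O)C[C@@H](c1cc(OCOC)cc(OCOC)c1)O2
A1 | alternative 1 | 4,6-bis(benzyloxy)-2-hydroxybenzaldehyde | O=Cc1c(O)cc(OCc2ccccc2)cc1OCc1ccccc1
A2 | alternative 1 | 3,5-bis(tert-butyldimethylsilyloxy)styrene | C=Cc1cc(O[Si](C)(C)C(C)(C)C)cc(O[Si](C)(C)C(C)(C)C)c1
A3 | alternative 1 | (2S,4S)-5,7-bis(benzyloxy)-2-[3,5-bis(tert-butyldimethylsilyloxy)phenyl]-4-methoxychroman | CO[C@H]1C[C@@H](c2cc(O[Si](C)(C)C(C)(C)C)cc(O[Si](C)(C)C(C)(C)C)c2)Oc2cc(OCc3ccccc3)cc(OCc3ccccc3)c21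
A4 | alternative 2 | (S)-5,7-bis(allyloxy)-3',5'-bis(methoxymethoxy)flavanone | O=C1C[C@@H](c2cc(OCOC)cc(OCOC)c2)Oc2cc(OCC=C)cc(OCC=C)c21
A5 | alternative 2 | (S)-6,8-diallyl-5,7-dihydroxy-3',5'-bis(methoxymethoxy)flavanone | C=CCc1c(O)c(CC=C)c2c(c1O)C(=O)C[C@@H](c1cc(OCOC)cc(OCOC)c1)O2
A6 | alternative 3 | 2-{(1R,3S)-3-[3,5-bis(methoxymethoxy)phenyl]-1,3-dihydroxypropyl}-3,5-bis(methoxymethoxy)-4,6-bis(3-methylbut-2-enyl)phenyl trifluoromethanesulfonate | CC(C)=CCc1c(OCOC)c(CC=C(C)C)c(OS(=O)(=O)C(F)(F)F)c(c1OCOC)[C@H](O)C[C@@H](c1cc(OCOC)cc(OCOC)c1)O
A7 | alternative 3 | (2S,4R)-5,7,3',5'-tetrakis(methoxymethoxy)-6,8-diprenylflavan-4-ol | CC(C)=CCc1c(OCOC)c(CC=C(C)C)c2c(c1OCOC)[C@H](O)C[C@@H](c1cc(OCOC)cc(OCOC)c1)O2
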